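**Plan**
- Retrosynthetic cuts, in order: the C3 configuration (base epimerisation); the bond from ring A to its benzylic carbon, together with both benzylic C–O bonds (aryl Grignard addition, hydrogenolysis); C4–C5 and O1–C2 of the lactone in one operation (aldol with formaldehyde, lactonisation); the bond from C3 to the future C4 (enolate allylation, alkene cleavage); the ring B side chain (Wittig).
- Enabling feature: in the lactone (O1, C2=O, C3 carrying the CH2 of ring B = 4-hydroxy-3,5-dimethoxyphenyl, C4 carrying the CH2 of ring A = 3,4-dimethoxyphenyl, C5 = OCH2), C5 is unsubstituted and so is formaldehyde. The exocyclic carbon on C4 can be held as a formyl group, which makes C4–H enolisable and later becomes the benzylic carbon of ring A. The C2 ester lies 1,4 to the new hydroxyl.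
- Forward: the ring B chain is built linearly from syringaldehyde, the lactone (the only ring formed) closes in step 6, and ring A is attached in step 7.
- Stereochemistry: C4 comes from the (S)-diarylprolinol silyl ether in step 6 (catalyst control). C3 is carried as a mixture and set trans to C4 by thermodynamic epimerisation in step 9.

Key step: step 6

Remark on the chemistry: lactone numbering (O1, C2 carbonyl, C3, C4, C5) is used for all lactones. The (S)-catalyst is assumed to follow the usual steric-shielding model of diarylprolinol silyl ethers, which predicts 4R.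

**Step 1**
Reactants: 1 syringaldehyde; 2 methyl (triphenylphosphoranylidene)acetate
Product: 3 methyl (E)-3-(4-hydroxy-3,5-dimethoxyphenyl)prop-2-enoate (methyl sinapate)
Conditions: toluene, 100 °C
Reagents that add atoms: none
Why: Wittig olefination with a stabilised ylide tolerates the free phenol and should give the E-cinnamate, whose geometry is irrelevant because the alkene is saturated next.

**Step 2**
Reactants: 3 methyl sinapate
Product: 4 methyl 3-(4-hydroxy-3,5-dimethoxyphenyl)propanoate
Conditions: H2 (1 atm), 10% Pd/C, MeOH, rt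
Reagents that add atoms: none
Why: Heterogeneous catalytic hydrogenation of the conjugated alkene, placed before benzylation so that no benzyl ether is exposed to H2 and Pd/C at this stage.

**Step 3**
Reactants: 4 methyl 3-(4-hydroxy-3,5-dimethoxyphenyl)propanoate; 5 benzyl bromide
Product: 6 methyl 3-(4-benzyloxy-3,5-dimethoxyphenyl)propanoate
Conditions: K2CO3, DMF, 50 °C
Reagents that add atoms: none
Why: Williamson etherification of the acidic 2,6-dimethoxyphenol masks the phenol for the enolate and Grignard steps with a group that the later hydrogenolysis removes at no extra cost.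

**Step 4**
Reactants: 6 methyl 3-(4-benzyloxy-3,5-dimethoxyphenyl)propanoate; 7 allyl bromide
Product: 9 methyl 2-(4-benzyloxy-3,5-dimethoxybenzyl)pent-4-enoate (racemic), via lithium enolate 8 (not isolated)
Conditions: LiN(iPr)2 (LDA, 1.1 equiv), THF, −78 °C; then allyl bromide, −78 °C to 0 °C
Reagents that add atoms: none
Why: Ester enolate alkylation (kinetic lithium enolate, SN2 on an allylic bromide) attaches the unit whose CH2 becomes C4 and whose internal alkene carbon becomes the formyl carbon; the future C3 is formed racemic on purpose.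

**Step 5**
Reactants: 9 methyl 2-(4-benzyloxy-3,5-dimethoxybenzyl)pent-4-enoate
Product: 11 methyl 2-(4-benzyloxy-3,5-dimethoxybenzyl)-4-oxobutanoate (racemic), via diol 10 (not isolated)
Conditions: OsO4 (2 mol %), NaIO4 (4 equiv), 2,6-lutidine (2 equiv), 1,4-dioxane/H2O (3:1), rt
Reagents that add atoms: osmium tetroxide, O=[Os](=O)(=O)=O (delivers the oxygen atoms of the diol); sodium periodate, [Na+].[O-]I(=O)(=O)=O (reoxidant that restores that oxygen to osmium)
Why: Lemieux–Johnson oxidation (dihydroxylation, then periodate glycol cleavage) with lutidine buffering should cleave the terminal alkene to the aldehyde without exposing the electron-rich arene to ozone.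

**Step 6**
Reactants: 11 methyl 2-(4-benzyloxy-3,5-dimethoxybenzyl)-4-oxobutanoate; 12 formaldehyde (37% aqueous solution)
Product: 14 (3R)-4-(4-benzyloxy-3,5-dimethoxybenzyl)-5-oxotetrahydrofuran-3-carbaldehyde (the 4-formyl lactone; 4R in lactone numbering; C3 epimer mixture), via hydroxy aldehyde 13 (not isolated)
Conditions: (S)-α,α-diphenylprolinol trimethylsilyl ether (20 mol %), 37% aq. HCHO (3 equiv), KH2PO4/K2HPO4 buffer (pH 7), toluene, rt; then pyridinium p-toluenesulfonate (cat.), CH2Cl2, rt
Reagents that add atoms: none
Why: The catalyst condenses with the formyl group of 11 to the E-enamine at C4, whose face syn to the diphenyl(trimethylsilyloxy)methyl group is blocked, so formaldehyde is attacked from the open (Si) face to form C4–C5 and, after iminium hydrolysis, give hydroxy aldehyde 13 with the 4R configuration. The closest known reaction type is the diarylprolinol silyl ether-catalysed enantioselective α-hydroxymethylation (cross-aldol) of aldehydes with aqueous formaldehyde under buffered conditions. The lactone closes by 5-exo-trig acyl substitution of the primary hydroxyl of 13 on the methyl ester (O1–C2 bond), promoted by mild acid with loss of methanol. The one new stereocentre, C4, is under catalyst control and must override the adjacent racemic C3, which therefore appears as both epimers. Cross- over self-aldol selectivity rests on formaldehyde being non-enolisable and the most electrophilic partner while 11 is a β-branched, slowly self-condensing donor, and the neutral buffer should hold back Mannich-type α-methylenation. Lactonisation fixes the distinction between the CHO and CH2OH arms that defines C4 and blocks retro-aldol and dehydration, because loss of the ring carboxylate from the C4 enol would be the reverse of a 5-endo-trig closure.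

**Step 7**
Reactants: 14 the (4R)-4-formyl lactone; 15 4-bromo-1,2-dimethoxybenzene (4-bromoveratrole)
Product: 17 (4R)-3-(4-benzyloxy-3,5-dimethoxybenzyl)-4-[(3,4-dimethoxyphenyl)(hydroxy)methyl]dihydrofuran-2(3H)-one (epimer mixture at C3 and at the carbinol carbon), via arylmagnesium bromide 16 (not isolated)
Conditions: Mg, THF, rt (15 to 16); then 16 (1.1 equiv) added dropwise to freshly prepared 14, THF, −78 °C; aq. NH4Cl at −78 °C
Reagents that add atoms: none
Why: Grignard 1,2-addition to the aldehyde, by far the most electrophilic carbonyl present, should outpace both attack on the lactone and enolisation at C4 when the reagent is added slowly at −78 °C; the new carbinol centre is left undefined because it is removed in step 8.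

**Step 8**
Reactants: 17 the benzylic alcohol
Product: 18 (4R)-4-(3,4-dimethoxybenzyl)-3-(4-hydroxy-3,5-dimethoxybenzyl)dihydrofuran-2(3H)-one (C3 epimer mixture)
Conditions: H2 (3 atm), 10% Pd/C, AcOH, rt
Reagents that add atoms: none
Why: Pd-catalysed hydrogenolysis should cleave the aryl benzyl ether and the benzylic C–OH bond activated by the para-methoxy group in weakly acidic medium in one operation, without touching C4.

**Step 9**
Reactants: 18 the C3 epimer mixture
Product: 19 (3R,4R)-4-(3,4-dimethoxybenzyl)-3-(4-hydroxy-3,5-dimethoxybenzyl)dihydrofuran-2(3H)-one (trans; the target)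
Conditions: DBU (3 equiv), THF, 60 °C, argon; then aq. NH4Cl
Reagents that add atoms: none
Why: Base-mediated epimerisation through the lactone enolate at C3, the only acidic C–H once the phenol is deprotonated, should equilibrate the mixture to the thermodynamically preferred trans lactone, so the fixed 4R centre dictates 3R.

**Compound list**
1 | syringaldehyde | COc1cc(C=O)cc(OC)c1O | starting material
2 | methyl (triphenylphosphoranylidene)acetate | COC(=O)C=P(c1ccccc1)(c1ccccc1)c1ccccc1 | starting material
3 | methyl (E)-3-(4-hydroxy-3,5-dimethoxyphenyl)prop-2-enoate | COC(=O)/C=C/c1cc(OC)c(O)c(OC)c1 | intermediate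
4 | methyl 3-(4-hydroxy-3,5-dimethoxyphenyl)propanoate | COC(=O)CCc1cc(OC)c(O)c(OC)c1 | intermediate
5 | benzyl bromide | BrCc1ccccc1 | starting material
6 | methyl 3-(4-benzyloxy-3,5-dimethoxyphenyl)propanoate | COC(=O)CCc1cc(OC)c(OCc2ccccc2)c(OC)c1 | intermediate
7 | allyl bromide | C=CCBr | starting material
8 | lithium enolate of 6 (not isolated) | [Li+].COC([O-])=CCc1cc(OC)c(OCc2ccccc2)c(OC)c1 | intermediate
9 | methyl 2-(4-benzyloxy-3,5-dimethoxybenzyl)pent-4-enoate (racemic) | COC(=O)C(CC=C)Cc1cc(OC)c(OCc2ccccc2)c(OC)c1 | intermediate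
10 | methyl 2-(4-benzyloxy-3,5-dimethoxybenzyl)-4,5-dihydroxypentanoate (diastereomer mixture; not isolated) | COC(=O)C(CC(O)CO)Cc1cc(OC)c(OCc2ccccc2)c(OC)c1 | intermediate
11 | methyl 2-(4-benzyloxy-3,5-dimethoxybenzyl)-4-oxobutanoate (racemic) | COC(=O)C(CC=O)Cc1cc(OC)c(OCc2ccccc2)c(OC)c1 | intermediate
12 | formaldehyde | C=O | starting material
13 | methyl (3R)-2-(4-benzyloxy-3,5-dimethoxybenzyl)-3-formyl-4-hydroxybutanoate (C2 epimer mixture; not isolated) | O=C[C@@H](CO)C(C(=O)OC)Cc1cc(OC)c(OCc2ccccc2)c(OC)c1 | intermediate
14 | (3R)-4-(4-benzyloxy-3,5-dimethoxybenzyl)-5-oxotetrahydrofuran-3-carbaldehyde (4R in lactone numbering; C3 epimer mixture) | O=C[C@H]1COC(=O)C1Cc1cc(OC)c(OCc2ccccc2)c(OC)c1 | intermediate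
15 | 4-bromo-1,2-dimethoxybenzene (4-bromoveratrole) | COc1ccc(Br)cc1OC | starting material
16 | 3,4-dimethoxyphenylmagnesium bromide (not isolated) | COc1ccc([Mg]Br)cc1OC | intermediate
17 | (4R)-3-(4-benzyloxy-3,5-dimethoxybenzyl)-4-[(3,4-dimethoxyphenyl)(hydroxy)methyl]dihydrofuran-2(3H)-one (epimers at C3 and carbinol carbon) | COc1ccc(C(O)[C@H]2COC(=O)C2Cc2cc(OC)c(OCc3ccccc3)c(OC)c2)cc1OC | intermediate
18 | (4R)-4-(3,4-dimethoxybenzyl)-3-(4-hydroxy-3,5-dimethoxybenzyl)dihydrofuran-2(3H)-one (C3 epimer mixture) | COc1ccc(C[C@H]2COC(=O)C2Cc2cc(OC)c(O)c(OC)c2)cc1OC | intermediate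
19 | (3R,4R)-4-(3,4-dimethoxybenzyl)-3-(4-hydroxy-3,5-dimethoxybenzyl)dihydrofuran-2(3H)-one (trans) | COc1ccc(C[C@H]2COC(=O)[C@@H]2Cc2cc(OC)c(O)c(OC)c2)cc1OC | target

Total step count: 9. Longest linear sequence: 9 steps (1 to 19).

**Steps most likely to fail**

Step 6. The risks are erosion of facial selectivity at C4 in the C3 series that is mismatched with the catalyst, amine- or acid-mediated epimerisation of the product aldehyde, and diversion into α-methylenation. The fallback sets out from 11 and moves the enantio-determining aldol to the aryl aldehyde. L-Proline-catalysed cross-aldol of 11 with 3,4-dimethoxybenzaldehyde (DMF, 4 °C) should give the anti adduct methyl (3S)-2-(4-benzyloxy-3,5-dimethoxybenzyl)-4-(3,4-dimethoxyphenyl)-3-formyl-4-hydroxybutanoate F1. Here the hydrogen-bond-directed enamine face places the aryl carbinol arm where the main route has its formyl group. NaBH4 in MeOH at −20 °C then reduces the formyl group to the diol ester methyl (3R)-2-(4-benzyloxy-3,5-dimethoxybenzyl)-4-(3,4-dimethoxyphenyl)-4-hydroxy-3-(hydroxymethyl)butanoate F2. Its primary hydroxyl lactonises onto the ester with pyridinium p-toluenesulfonate in CH2Cl2. The route is rejoined at 17 and the Grignard step is no longer needed.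

Step 7. The risks are deprotonation at C4 by the basic Grignard reagent (epimerisation) and competing addition to the lactone carbonyl. The fallback sets out from 14 and makes the aryl–CH2 bond by cross-coupling. NaBH4 (MeOH/CH2Cl2, −40 °C, no alkoxide base, so that the free and ring CH2O arms cannot exchange) gives (4S)-3-(4-benzyloxy-3,5-dimethoxybenzyl)-4-(hydroxymethyl)dihydrofuran-2(3H)-one F3. I2, PPh3 and imidazole (CH2Cl2, 0 °C) give (4R)-3-(4-benzyloxy-3,5-dimethoxybenzyl)-4-(iodomethyl)dihydrofuran-2(3H)-one F4. Nickel-catalysed reductive cross-electrophile coupling with 15 (NiI2, 4,4'-di-tert-butyl-2,2'-bipyridine, Zn, N,N-dimethylacetamide, 60 °C) gives (4R)-3-(4-benzyloxy-3,5-dimethoxybenzyl)-4-(3,4-dimethoxybenzyl)dihydrofuran-2(3H)-one F5. Neutral hydrogenolysis (H2, 10% Pd/C, EtOAc) removes the benzyl ether and rejoins the route at 18.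

Step 8. The risks are acid-promoted ionisation of the benzylic alcohol followed by Friedel–Crafts closure onto ring B, and stalling at the benzylic alcohol once the benzyl ether has gone. The fallback sets out from 17 and activates the carbinol as an ester. Ac2O, pyridine and catalytic 4-dimethylaminopyridine (CH2Cl2, 0 °C) give (4R)-4-[acetoxy(3,4-dimethoxyphenyl)methyl]-3-(4-benzyloxy-3,5-dimethoxybenzyl)dihydrofuran-2(3H)-one F6. Hydrogenolysis of the benzylic acetate and the benzyl ether under neutral conditions (H2, 10% Pd/C, EtOAc/EtOH, rt) rejoins the route at 18.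

**Further compounds**
F1 | step 6 | methyl (3S)-2-(4-benzyloxy-3,5-dimethoxybenzyl)-4-(3,4-dimethoxyphenyl)-3-formyl-4-hydroxybutanoate | COC(=O)C(Cc1cc(OC)c(OCc2ccccc2)c(OC)c1)[C@H](C=O)C(O)c1ccc(OC)c(OC)c1
F2 | step 6 | methyl (3R)-2-(4-benzyloxy-3,5-dimethoxybenzyl)-4-(3,4-dimethoxyphenyl)-4-hydroxy-3-(hydroxymethyl)butanoate | COC(=O)C(Cc1cc(OC)c(OCc2ccccc2)c(OC)c1)[C@H](CO)C(O)c1ccc(OC)c(OC)c1
F3 | step 7 | (4S)-3-(4-benzyloxy-3,5-dimethoxybenzyl)-4-(hydroxymethyl)dihydrofuran-2(3H)-one | OC[C@H]1COC(=O)C1Cc1cc(OC)c(OCc2ccccc2)c(OC)c1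
F4 | step 7 | (4R)-3-(4-benzyloxy-3,5-dimethoxybenzyl)-4-(iodomethyl)dihydrofuran-2(3H)-one | IC[C@H]1COC(=O)C1Cc1cc(OC)c(OCc2ccccc2)c(OC)c1
F5 | step 7 | (4R)-3-(4-benzyloxy-3,5-dimethoxybenzyl)-4-(3,4-dimethoxybenzyl)dihydrofuran-2(3H)-one | COc1ccc(C[C@H]2COC(=O)C2Cc2cc(OC)c(OCc3ccccc3)c(OC)c2)cc1OC
F6 | step 8 | (4R)-4-[acetoxy(3,4-dimethoxyphenyl)methyl]-3-(4-benzyloxy-3,5-dimethoxybenzyl)dihydrofuran-2(3H)-one | COc1ccc(C(OC(C)=O)[C@H]2COC(=O)C2Cc2cc(OC)c(OCc3ccccc3)c(OC)c2)cc1OC
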